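**Plan**

- Numbering: hexanoic acid C1–C6; its C2 side chain C1'–C7' (C4' bears the methyl, C7' is the ketone carbon); pyranone ring O1–C6.
- Retrosynthetic cuts, in order: C7'–C3(ring), by O-acylation and O→C acyl shift onto a preformed (6R)-dihydropyranone; then C3'–C4', by a copper-catalysed γ-selective, 1,3-anti allyl–alkyl coupling; then C2–C1', by dianion allylation.
- Enabling feature: exactly two methylenes, C5' and C6', lie between C4' and the C7' carbonyl carbon, and C1'–C3' is an unbranched trimethylene. C5'=C6' can therefore be an alkene, C6' (next to C7', carried as CH2OBn) a phosphate-bearing carbinol whose chirality is passed to C4', and C3' the end of an allyl group hydroborated in the flask.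
- Forward order: fragment 1 (C1–C6 with the C1'–C3' allyl group) and fragment 2 (C4'–C7', the C4' methyl as a (Z)-propenyl end) are joined at C3'–C4'. One hydrogenation removes the alkene and the benzyl group, C7' is oxidised to the acid, the only ring is made separately and attached last, and one acid step frees the acid and the alcohol.
- Stereochemistry: C4 from (S)-2-methylbutanoic acid; C3 by Noyori hydrogenation; C2 by anti-selective Fráter–Seebach allylation; C4' by 1,3-chirality transfer from an (R)-carbinol set by asymmetric transfer hydrogenation; ring C6 from ethyl (R)-3-hydroxybutanoate.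

Key step: step 9

Remark: the acyl pyranone is written throughout as the 4-hydroxy enol tautomer of the given structure (the chelated tricarbonyl tautomers are the same compound), and 19 is likewise written as its enol. The Weinreb amide 7 is taken as a commercial starting material.

**Route**

Step 1
Reactants: 1 (S)-2-methylbutanoic acid
Product: 3 tert-butyl (S)-4-methyl-3-oxohexanoate, via acyl imidazolide 2 (not isolated)
Conditions: CDI, THF, rt; then Mg(O2CCH2CO2tBu)2, THF, rt → 40 °C; aq. HCl work-up
Reagents that add atoms: magnesium bis(mono-tert-butyl malonate), [Mg+2].[O-]C(=O)CC(=O)OC(C)(C)C.[O-]C(=O)CC(=O)OC(C)(C)C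
Why: Decarboxylative Claisen condensation of the acyl imidazolide with the neutral magnesium malonate half-ester should give the β-keto ester without enolising the C4 stereocenter.

Step 2
Reactants: 3 tert-butyl (S)-4-methyl-3-oxohexanoate
Product: 4 tert-butyl (3S,4S)-3-hydroxy-4-methylhexanoate
Conditions: H2 (4 atm), RuCl2[(R)-BINAP] (0.5 mol%), MeOH, 50 °C
Reagents that add atoms: none
Why: Noyori asymmetric hydrogenation of a β-keto ester; the (R)-BINAP catalyst should deliver hydrogen to the face that gives (R)-3-hydroxybutanoate from acetoacetate, called 3S here because sec-butyl outranks CH2CO2tBu, with catalyst control dominating over the C4 center.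

Step 3
Reactants: 4 tert-butyl (3S,4S)-3-hydroxy-4-methylhexanoate
Product: 5 tert-butyl (2R,3R,4S)-3-hydroxy-4-methyl-2-(prop-2-en-1-yl)hexanoate
Conditions: LiN(iPr)2 (2.2 equiv), THF, −50 → −20 °C; allyl bromide, DMPU, −78 → 0 °C; aq. NH4Cl
Reagents that add atoms: allyl bromide, C=CCBr
Why: Fráter–Seebach alkylation; the lithium-chelated alkoxide–enolate dianion should be allylated on the face opposite the C3 sec-butyl group, which sets C2 in the 2,3-anti sense.

Step 4
Reactants: 5 tert-butyl (2R,3R,4S)-3-hydroxy-4-methyl-2-(prop-2-en-1-yl)hexanoate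
Product: 6 tert-butyl (2R,3R,4S)-4-methyl-2-(prop-2-en-1-yl)-3-[(triethylsilyl)oxy]hexanoate
Conditions: Et3SiCl, imidazole, DMAP (cat.), DMF, rt → 40 °C
Reagents that add atoms: chlorotriethylsilane, CC[Si](Cl)(CC)CC
Why: Standard silylation that leaves the tert-butyl ester untouched and masks the hydroxyl against B–H and alkoxide in step 9.

Step 5
Reactants: 7 2-(benzyloxy)-N-methoxy-N-methylacetamide
Product: 8 1-(benzyloxy)pent-3-yn-2-one
Conditions: CH3C≡CMgBr, THF, −20 → 0 °C; aq. NH4Cl
Reagents that add atoms: prop-1-ynylmagnesium bromide, CC#C[Mg]Br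
Why: Weinreb ketone synthesis; the chelated tetrahedral intermediate should prevent over-addition to the ynone.

Step 6
Reactants: 8 1-(benzyloxy)pent-3-yn-2-one
Product: 9 (R)-1-(benzyloxy)pent-3-yn-2-ol
Conditions: Ru(p-cymene)[(S,S)-TsNCH(Ph)CH(Ph)NH] (1 mol%), iPrOH, rt
Reagents that add atoms: none
Why: Noyori asymmetric transfer hydrogenation of an alkynyl ketone, the alkyne taking the place of the aryl group in the six-membered hydride-transfer transition state, so the (S,S)-catalyst should give the carbinol that is R here because CH2OBn outranks the alkyne.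

Step 7
Reactants: 9 (R)-1-(benzyloxy)pent-3-yn-2-ol
Product: 10 (R,Z)-1-(benzyloxy)pent-3-en-2-ol
Conditions: H2 (1 atm), Pd/CaCO3 poisoned with Pb(OAc)2, quinoline, EtOAc, rt
Reagents that add atoms: none
Why: Lindlar semihydrogenation; syn delivery of hydrogen should give the Z-alkene and leave the carbinol center and the benzyl ether alone.

Step 8
Reactants: 10 (R,Z)-1-(benzyloxy)pent-3-en-2-ol
Product: 11 (R,Z)-1-(benzyloxy)pent-3-en-2-yl diethyl phosphate
Conditions: (EtO)2P(O)Cl, pyridine, DMAP (cat.), CH2Cl2, 0 °C → rt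
Reagents that add atoms: diethyl chlorophosphate, CCOP(=O)(Cl)OCC
Why: O-phosphorylation forms a P–O bond only, so C2 keeps its configuration, and the adjacent CH2OBn group should disfavour ionisation of the secondary allylic phosphate.

Step 9
Reactants: 6 tert-butyl (2R,3R,4S)-4-methyl-2-(prop-2-en-1-yl)-3-[(triethylsilyl)oxy]hexanoate, 11 (R,Z)-1-(benzyloxy)pent-3-en-2-yl diethyl phosphate
Product: 13 tert-butyl (2R,3R,4S)-2-[(4S,5E)-7-(benzyloxy)-4-methylhept-5-en-1-yl]-4-methyl-3-[(triethylsilyl)oxy]hexanoate, via B-alkyl-9-BBN 12 (not isolated)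
Conditions: 6, (9-BBN-H)2, THF, 60 °C; then KOtBu (slightly less than the borane), CuOAc (10 mol%), 11, THF, 60 °C
Reagents that add atoms: none
Why: 9-BBN-H adds anti-Markovnikov to the terminal alkene of 6 to give the primary alkylborane 12, KOtBu converts it into the alkyl(tert-butoxy)borate, which passes the primary alkyl group to monovalent copper, and the alkylcopper adds across C3=C4 of 11 with C–C bond formation at C4 (γ) on the face opposite the C2–O bond, after which anti β-elimination of copper diethyl phosphate releases the (E)-C5'=C6' alkene. The closest known reaction type is the copper-catalysed γ-selective, 1,3-anti stereospecific allyl–alkyl coupling of alkyl-9-BBN reagents with secondary (Z)-allylic phosphates. No ring is closed. The new C4' stereocenter is controlled by the (R)-configured C2 of 11 together with the Z geometry: allylic 1,3-strain with the Z-methyl holds the C2–H bond in the alkene plane so that one rotamer reacts, and anti delivery to C4 should give 4'S while C2 becomes the sp2 carbon C6'. The step needs γ over α attack, anti over syn delivery and survival of the ester and silyl ether; the phosphate leaving group with an alkylcopper generated from the borate favours γ, the Z geometry with tert-butoxide in THF favours the anti course, and forming the borate before CuOAc and 11 are added leaves no free alkoxide to enolise the tert-butyl ester.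

Step 10
Reactants: 13 tert-butyl (2R,3R,4S)-2-[(4S,5E)-7-(benzyloxy)-4-methylhept-5-en-1-yl]-4-methyl-3-[(triethylsilyl)oxy]hexanoate
Product: 15 tert-butyl (2R,3R,4S)-2-[(4S)-7-hydroxy-4-methylheptyl]-4-methyl-3-[(triethylsilyl)oxy]hexanoate, via saturated benzyl ether 14 (not isolated)
Conditions: H2 (1 atm), 5% Pt/C, EtOAc, rt; then 20% Pd(OH)2/C, H2 (1 atm), EtOAc, rt
Reagents that add atoms: none
Why: Catalytic hydrogenation on Pt should saturate the C5'=C6' alkene without the double-bond migration toward C4' that Pd can cause, and Pd(OH)2 then hydrogenolyses the no longer allylic benzyl ether, the TES ether and tert-butyl ester being stable in EtOAc.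

Step 11
Reactants: 15 tert-butyl (2R,3R,4S)-2-[(4S)-7-hydroxy-4-methylheptyl]-4-methyl-3-[(triethylsilyl)oxy]hexanoate
Product: 16 (4S,8R,9R,10S)-8-(tert-butoxycarbonyl)-4,10-dimethyl-9-[(triethylsilyl)oxy]dodecanoic acid
Conditions: TEMPO (cat.), NaOCl (cat.), NaClO2, MeCN/phosphate buffer (pH 6.7), 35 °C
Reagents that add atoms: sodium chlorite, [Na+].[O-]Cl=O
Why: Oxoammonium oxidation to the aldehyde and Pinnick-type chlorite oxidation in the same flask should give the acid at near-neutral pH, which the TES ether and tert-butyl ester tolerate.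

Step 12
Reactants: 17 ethyl (R)-3-hydroxybutanoate
Product: 18 tert-butyl (R)-5-hydroxy-3-oxohexanoate
Conditions: tBuOAc, LiN(iPr)2 (3.5 equiv each), THF, −78 °C; then 17, −78 → −20 °C; aq. NH4Cl
Reagents that add atoms: tert-butyl acetate, CC(=O)OC(C)(C)C
Why: Crossed Claisen condensation on the unprotected hydroxy ester, the excess enolate absorbing the hydroxyl and product protons, does not touch the stereocenter.

Step 13
Reactants: 18 tert-butyl (R)-5-hydroxy-3-oxohexanoate
Product: 19 (R)-4-hydroxy-6-methyl-5,6-dihydro-2H-pyran-2-one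
Conditions: TFA, CH2Cl2, rt
Reagents that add atoms: none
Why: Acidolysis of the tert-butyl ester and 6-exo-trig lactonisation of the δ-hydroxy β-keto acid should outrun decarboxylation, and the C–O bond at the stereocenter is not broken.

Step 14
Reactants: 16 (4S,8R,9R,10S)-8-(tert-butoxycarbonyl)-4,10-dimethyl-9-[(triethylsilyl)oxy]dodecanoic acid, 19 (R)-4-hydroxy-6-methyl-5,6-dihydro-2H-pyran-2-one
Product: 21 tert-butyl (2R,3R,4S)-2-{(4S)-7-[(6R)-4-hydroxy-6-methyl-2-oxo-5,6-dihydro-2H-pyran-3-yl]-4-methyl-7-oxoheptyl}-4-methyl-3-[(triethylsilyl)oxy]hexanoate, via enol ester 20 (not isolated)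
Conditions: DCC, DMAP (1.2 equiv), CH2Cl2, 0 °C → rt, then 40 °C
Reagents that add atoms: none
Why: Steglich O-acylation of the vinylogous acid followed by a DMAP-mediated Fries-type 1,3 O→C acyl shift through the acylpyridinium/dione enolate ion pair should give the hydrogen-bonded C3-acyl tricarbonyl, the thermodynamic product.

Step 15
Reactants: 21 tert-butyl (2R,3R,4S)-2-{(4S)-7-[(6R)-4-hydroxy-6-methyl-2-oxo-5,6-dihydro-2H-pyran-3-yl]-4-methyl-7-oxoheptyl}-4-methyl-3-[(triethylsilyl)oxy]hexanoate
Product: 22 (2R,3R,4S)-3-hydroxy-2-{(4S)-7-[(6R)-4-hydroxy-6-methyl-2-oxo-5,6-dihydro-2H-pyran-3-yl]-4-methyl-7-oxoheptyl}-4-methylhexanoic acid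
Conditions: TFA/CH2Cl2 (1:1), H2O (5 equiv), 0 °C → rt
Reagents that add atoms: none
Why: Acidolysis should remove the tert-butyl ester and the TES ether in one operation, and the absence of base avoids retro-aldol cleavage of the β-hydroxy acid and β-elimination of the lactone.

**Compound list**

1 | (S)-2-methylbutanoic acid | CC[C@H](C)C(=O)O | starting material
2 | (S)-1-(1H-imidazol-1-yl)-2-methylbutan-1-one | CC[C@H](C)C(=O)n1ccnc1 | intermediate
3 | tert-butyl (S)-4-methyl-3-oxohexanoate | CC[C@H](C)C(=O)CC(=O)OC(C)(C)C | intermediate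
4 | tert-butyl (3S,4S)-3-hydroxy-4-methylhexanoate | CC[C@H](C)[C@@H](O)CC(=O)OC(C)(C)C | intermediate
5 | tert-butyl (2R,3R,4S)-3-hydroxy-4-methyl-2-(prop-2-en-1-yl)hexanoate | CC[C@H](C)[C@@H](O)[C@@H](CC=C)C(=O)OC(C)(C)C | intermediate
6 | tert-butyl (2R,3R,4S)-4-methyl-2-(prop-2-en-1-yl)-3-[(triethylsilyl)oxy]hexanoate | CC[C@H](C)[C@@H](O[Si](CC)(CC)CC)[C@@H](CC=C)C(=O)OC(C)(C)C | intermediate
7 | 2-(benzyloxy)-N-methoxy-N-methylacetamide | CON(C)C(=O)COCc1ccccc1 | starting material
8 | 1-(benzyloxy)pent-3-yn-2-one | CC#CC(=O)COCc1ccccc1 | intermediate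
9 | (R)-1-(benzyloxy)pent-3-yn-2-ol | CC#C[C@@H](O)COCc1ccccc1 | intermediate
10 | (R,Z)-1-(benzyloxy)pent-3-en-2-ol | C/C=C\[C@@H](O)COCc1ccccc1 | intermediate
11 | (R,Z)-1-(benzyloxy)pent-3-en-2-yl diethyl phosphate | C/C=C\[C@@H](OP(=O)(OCC)OCC)COCc1ccccc1 | intermediate
12 | tert-butyl (2R,3R,4S)-2-[3-(9-borabicyclo[3.3.1]nonan-9-yl)propyl]-4-methyl-3-[(triethylsilyl)oxy]hexanoate | CC[C@H](C)[C@@H](O[Si](CC)(CC)CC)[C@@H](CCCB1C2CCCC1CCC2)C(=O)OC(C)(C)C | intermediate
13 | tert-butyl (2R,3R,4S)-2-[(4S,5E)-7-(benzyloxy)-4-methylhept-5-en-1-yl]-4-methyl-3-[(triethylsilyl)oxy]hexanoate | CC[C@H](C)[C@@H](O[Si](CC)(CC)CC)[C@@H](CCC[C@H](C)/C=C/COCc1ccccc1)C(=O)OC(C)(C)C | intermediate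
14 | tert-butyl (2R,3R,4S)-2-[(4S)-7-(benzyloxy)-4-methylheptyl]-4-methyl-3-[(triethylsilyl)oxy]hexanoate | CC[C@H](C)[C@@H](O[Si](CC)(CC)CC)[C@@H](CCC[C@H](C)CCCOCc1ccccc1)C(=O)OC(C)(C)C | intermediate
15 | tert-butyl (2R,3R,4S)-2-[(4S)-7-hydroxy-4-methylheptyl]-4-methyl-3-[(triethylsilyl)oxy]hexanoate | CC[C@H](C)[C@@H](O[Si](CC)(CC)CC)[C@@H](CCC[C@H](C)CCCO)C(=O)OC(C)(C)C | intermediate
16 | (4S,8R,9R,10S)-8-(tert-butoxycarbonyl)-4,10-dimethyl-9-[(triethylsilyl)oxy]dodecanoic acid | CC[C@H](C)[C@@H](O[Si](CC)(CC)CC)[C@@H](CCC[C@H](C)CCC(=O)O)C(=O)OC(C)(C)C | intermediate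
17 | ethyl (R)-3-hydroxybutanoate | C[C@@H](O)CC(=O)OCC | starting material
18 | tert-butyl (R)-5-hydroxy-3-oxohexanoate | C[C@@H](O)CC(=O)CC(=O)OC(C)(C)C | intermediate
19 | (R)-4-hydroxy-6-methyl-5,6-dihydro-2H-pyran-2-one | C[C@@H]1CC(O)=CC(=O)O1 | intermediate
20 | (6R)-6-methyl-2-oxo-5,6-dihydro-2H-pyran-4-yl (4S,8R,9R,10S)-8-(tert-butoxycarbonyl)-4,10-dimethyl-9-[(triethylsilyl)oxy]dodecanoate | CC[C@H](C)[C@@H](O[Si](CC)(CC)CC)[C@@H](CCC[C@H](C)CCC(=O)OC1=CC(=O)O[C@H](C)C1)C(=O)OC(C)(C)C | intermediate
21 | tert-butyl (2R,3R,4S)-2-{(4S)-7-[(6R)-4-hydroxy-6-methyl-2-oxo-5,6-dihydro-2H-pyran-3-yl]-4-methyl-7-oxoheptyl}-4-methyl-3-[(triethylsilyl)oxy]hexanoate | CC[C@H](C)[C@@H](O[Si](CC)(CC)CC)[C@@H](CCC[C@H](C)CCC(=O)C1=C(O)C[C@@H](C)OC1=O)C(=O)OC(C)(C)C | intermediate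
22 | (2R,3R,4S)-3-hydroxy-2-{(4S)-7-[(6R)-4-hydroxy-6-methyl-2-oxo-5,6-dihydro-2H-pyran-3-yl]-4-methyl-7-oxoheptyl}-4-methylhexanoic acid | CC[C@H](C)[C@@H](O)[C@@H](CCC[C@H](C)CCC(=O)C1=C(O)C[C@@H](C)OC1=O)C(=O)O | target

**Summary**

Total step count: 15.
Longest linear sequence: 9 steps (steps 1, 2, 3, 4, 9, 10, 11, 14, 15; the branch through steps 5–8 is equally long).

Steps most likely to fail:

1. Step 9. The benzyloxy oxygen next to the phosphate may coordinate copper, which could erode γ-selectivity or turn part of the delivery syn. Residual alkoxide may also enolise the α-branched ester and cause epimerisation at C2 or loss of the silyloxy group. The fallback sets out from 12 (made from 6 as in step 9) and moves the stereocontrol from chirality transfer to a catalyst-controlled hydrogenation. A B-alkyl Suzuki–Miyaura coupling of 12 with (E)-4-iodopent-3-en-1-ol F1 (from pent-3-yn-1-ol by Cp2Zr(H)Cl, then I2), run with PdCl2(dppf), AsPh3 and Cs2CO3 in DMF/THF/H2O, should give the trisubstituted homoallylic alcohol tert-butyl (2R,3R,4S)-2-[(4E)-7-hydroxy-4-methylhept-4-en-1-yl]-4-methyl-3-[(triethylsilyl)oxy]hexanoate F2. Hydroxyl-directed asymmetric hydrogenation of F2 with Ru(OAc)2[(R)-BINAP] under H2 (100 atm) in MeOH would then set C4'; the BINAP antipode is chosen by analogy with homoallylic terpene alcohols and should be confirmed on a model. This returns to the route at 15.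

2. Step 14. The enol ester 20 may resist the O→C acyl shift, or the dihydropyranone may open by β-elimination under DMAP. The fallback sets out from 16 and builds the ring onto the chain instead of acylating a preformed ring. Condensation of 16 with Meldrum's acid (DCC, DMAP, CH2Cl2) should give the acyl Meldrum's acid tert-butyl (2R,3R,4S)-2-[(4S)-7-(2,2-dimethyl-4,6-dioxo-1,3-dioxan-5-yl)-4-methyl-7-oxoheptyl]-4-methyl-3-[(triethylsilyl)oxy]hexanoate F3. Heating F3 with 17 in toluene at 90 °C generates the acylketene, which the secondary hydroxyl of 17 traps to give the β-keto ester tert-butyl (2R,3R,4S)-2-{(4S)-9-{[(2R)-4-ethoxy-4-oxobutan-2-yl]oxy}-4-methyl-7,9-dioxononyl}-4-methyl-3-[(triethylsilyl)oxy]hexanoate F4. Dieckmann cyclisation of F4 (KOtBu, tBuOH/THF, then mild acid) closes the pyranone and returns to the route at 21.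

3. Step 3. Dianion formation at the hindered β-hydroxy tert-butyl ester may be incomplete, O-allylation may compete, or facial selectivity may be lowered by the branched C4 substituent. The fallback sets out from 1 and replaces steps 1–3 by a reagent-controlled anti-aldol. Reduction of 1 with LiAlH4 gives (S)-2-methylbutan-1-ol F5, and TEMPO/PhI(OAc)2 oxidation gives (S)-2-methylbutanal F6, used crude to avoid racemisation. The (E)-boron enolate of commercial tert-butyl pent-4-enoate is formed with a C2-symmetric 1,2-diphenylethylenediamine bis(sulfonamide) bromoborane and Et3N in toluene/hexane, using the antipode that gives the (2R,3R)-anti adduct. Its addition to F6 at −78 °C should give the anti-aldol product directly, returning to the route at 5.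

**Further compounds**

F1 | step 9 | (E)-4-iodopent-3-en-1-ol | C/C(I)=C\CCO
F2 | step 9 | tert-butyl (2R,3R,4S)-2-[(4E)-7-hydroxy-4-methylhept-4-en-1-yl]-4-methyl-3-[(triethylsilyl)oxy]hexanoate | CC[C@H](C)[C@@H](O[Si](CC)(CC)CC)[C@@H](CCC/C(C)=C/CCO)C(=O)OC(C)(C)C
F3 | step 14 | tert-butyl (2R,3R,4S)-2-[(4S)-7-(2,2-dimethyl-4,6-dioxo-1,3-dioxan-5-yl)-4-methyl-7-oxoheptyl]-4-methyl-3-[(triethylsilyl)oxy]hexanoate | CC[C@H](C)[C@@H](O[Si](CC)(CC)CC)[C@@H](CCC[C@H](C)CCC(=O)C1C(=O)OC(C)(C)OC1=O)C(=O)OC(C)(C)C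
F4 | step 14 | tert-butyl (2R,3R,4S)-2-{(4S)-9-{[(2R)-4-ethoxy-4-oxobutan-2-yl]oxy}-4-methyl-7,9-dioxononyl}-4-methyl-3-[(triethylsilyl)oxy]hexanoate | CC[C@H](C)[C@@H](O[Si](CC)(CC)CC)[C@@H](CCC[C@H](C)CCC(=O)CC(=O)O[C@H](C)CC(=O)OCC)C(=O)OC(C)(C)C
F5 | step 3 | (S)-2-methylbutan-1-ol | CC[C@H](C)CO
F6 | step 3 | (S)-2-methylbutanal | CC[C@H](C)C=O
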